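**Retrosynthetic overview**

1. Numbering (longipinane): C1 ketone, C2=C3(Me), bridgeheads C4 and C11, C5, C6 (CMe2), C7 (O-isovaleryl), C8, C9 (O-tigloyl), C10 (quaternary, Me). Target 23 ⇐ 22 by loss of methanol across C2–C3.
2. Key disconnection, C3–C4 and C5–C11 together: 22 ⇐ 20, a monocyclic cycloheptene carrying a 3-methoxy-3-methylcyclobutanone on C10. A Lewis acid opens the four-membered ketone to a 1,4-zwitterion that adds across C4=C5. This two-carbon ring expansion (cyclobutanone → cyclohexanone) closes the six-membered ketone ring and the cyclobutane in one operation and sets C4, C5 and C11.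
3. Enabling feature: in the 3-methylcyclohex-2-enone ring (C1, C2, C3, C4, C5, C11) the carbonyl carbon C1 and the methyl-bearing C3 are 1,3-related, so C11–C1–C2–C3 is the opened form (C11 enolate, C3 oxocarbenium) of a 3-alkoxycyclobutanone. The other two ring atoms, C4–C5, are a cis double bond of the seven-membered ring, and the quaternary C10 ties C11 to C4, so the second bond can only close the cyclobutane C4–C5–C11–C10.
4. 20 ⇐ acid 16 (ketene + 2-methoxypropene [2+2]) ⇐ cis-fused acetal 10. In 10 the quaternary C10 (syn to O9) and the C4=C5 double bond come from a Heck-type radical cyclisation of an O9-tethered iodoacetal onto C10=C4 of cycloheptenol 6.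
5. 6 ⇐ RCM ⇐ 5 ⇐ Evans–Tishchenko reduction (sets C9, puts the isovalerate on O7) ⇐ 3 ⇐ zinc-catalysed aldol of 1 and 2 (sets C7). Ring order: seven-membered ring (step 3), temporary oxolane (step 5, opened in step 6), temporary cyclobutanone (step 10), then six-membered ring and cyclobutane together (step 11).

Key step: step 11

Remark: both ester groups of the target are already in place in step 11; they are assumed to sit as EtAlCl2 complexes and not to take part.

**Route**

Step 1
Reactants: 1 2,2-dimethylpent-4-enal; 2 3-methylbut-3-en-2-one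
Product: 3 (5R)-5-hydroxy-2,6,6-trimethylnona-1,8-dien-3-one
Conditions: (S,S)-ProPhenol (10 mol %), Et2Zn (20 mol %), 4 Å molecular sieves, THF, 0 °C, 2 in excess
Reagents that add atoms: 3-methylbut-3-en-2-one (2), CC(=O)C(C)=C
Why: Direct catalytic asymmetric aldol addition (dinuclear zinc–ProPhenol): the zinc enolate of the methyl ketone adds to the non-enolisable α-quaternary aldehyde inside the chiral pocket and sets C7 (5R in 3); the (S,S)-ligand is expected to give this sense by analogy with α-branched aldehydes, and its antipode would be used if the sense proves opposite.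

Step 2
Reactants: 3 (5R)-5-hydroxy-2,6,6-trimethylnona-1,8-dien-3-one; 4 3-methylbutanal
Product: 5 (3R,5R)-3-hydroxy-2,6,6-trimethylnona-1,8-dien-5-yl 3-methylbutanoate
Conditions: SmI2 (0.3 equiv), 4 (4 equiv), THF, −10 °C
Reagents that add atoms: 3-methylbutanal (4), CC(C)CC=O
Why: Evans–Tishchenko reduction: the samarium-bound hemiacetal of 4 delivers hydride to the ketone through a chair-like chelate, so the new carbinol C9 is 1,3-anti to C7 and the isovalerate of the target lands on O7 in the same event.

Step 3
Reactants: 5 (3R,5R)-3-hydroxy-2,6,6-trimethylnona-1,8-dien-5-yl 3-methylbutanoate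
Product: 6 (1R,6R)-6-hydroxy-2,2,5-trimethylcyclohept-4-en-1-yl 3-methylbutanoate
Conditions: second-generation Grubbs catalyst RuCl2(=CHPh)(PCy3)(H2IMes) (5 mol %), CH2Cl2 (5 mM), 40 °C
Reagents that add atoms: none
Why: Ring-closing metathesis of the allyl and isopropenyl groups should give the seven-membered ring with the trisubstituted C10=C4 double bond, helped by the gem-dimethyl group and tolerant of the free allylic alcohol; no stereocentre is formed.

Step 4
Reactants: 6 (1R,6R)-6-hydroxy-2,2,5-trimethylcyclohept-4-en-1-yl 3-methylbutanoate; 7 ethyl vinyl ether; 8 N-iodosuccinimide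
Product: 9 (1R,6R)-6-(1-ethoxy-2-iodoethoxy)-2,2,5-trimethylcyclohept-4-en-1-yl 3-methylbutanoate (both acetal epimers)
Conditions: 7 (3 equiv), 8 (1.3 equiv), CH2Cl2, −40 → 0 °C
Reagents that add atoms: ethyl vinyl ether (7), C=COCC; N-iodosuccinimide (8), O=C1CCC(=O)N1I
Why: Iodoalkoxylation of the enol ether (Ueno–Stork acetal formation): the iodonium ion of the electron-rich vinyl ether is opened by the C9 hydroxyl, giving the tethered primary iodide; the acetal epimers are of no consequence.

Step 5
Reactants: 9 (1R,6R)-6-(1-ethoxy-2-iodoethoxy)-2,2,5-trimethylcyclohept-4-en-1-yl 3-methylbutanoate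
Product: 10 (3aS,7R,8aR)-2-ethoxy-3a,6,6-trimethyl-3,3a,6,7,8,8a-hexahydro-2H-cyclohepta[b]furan-7-yl 3-methylbutanoate (cis-fused, both C2 epimers)
Conditions: Pd(PPh3)4 (10 mol %), 1,2,2,6,6-pentamethylpiperidine (2 equiv), benzene, CO (10 atm, not incorporated), 110 °C
Reagents that add atoms: none
Why: Heck-type cyclisation of an unactivated alkyl iodide at zerovalent palladium (radical–organometallic hybrid, Ueno–Stork ring closure): the primary radical adds 5-exo to C10 from the face of the O9 tether, so the quaternary centre is set syn to O9 in a cis-fused oxolane, and β-hydride elimination from C4 can only go towards C5 because C10 carries no hydrogen, which places the double bond at C4=C5.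

Step 6
Reactants: 10 (3aS,7R,8aR)-2-ethoxy-3a,6,6-trimethyl-3,3a,6,7,8,8a-hexahydro-2H-cyclohepta[b]furan-7-yl 3-methylbutanoate; 11 propane-1,3-dithiol
Product: 12 (1R,5S,6R)-5-(1,3-dithian-2-ylmethyl)-6-hydroxy-2,2,5-trimethylcyclohept-3-en-1-yl 3-methylbutanoate
Conditions: 11 (1.5 equiv), BF3·OEt2 (0.3 equiv), CH2Cl2, −20 °C
Reagents that add atoms: propane-1,3-dithiol (11), SCCCS
Why: Lewis-acid transthioacetalisation opens the cyclic mixed acetal to the acyclic 1,3-dithiane and frees the C9 hydroxyl without touching the ester or the alkene.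

Step 7
Reactants: 12 (1R,5S,6R)-5-(1,3-dithian-2-ylmethyl)-6-hydroxy-2,2,5-trimethylcyclohept-3-en-1-yl 3-methylbutanoate; 13 tigloyl chloride
Product: 14 (1R,2S,6R)-2-(1,3-dithian-2-ylmethyl)-2,5,5-trimethyl-6-[(3-methylbutanoyl)oxy]cyclohept-3-en-1-yl (2E)-2-methylbut-2-enoate
Conditions: 13 (3 equiv), pyridine, DMAP (0.3 equiv), CH2Cl2, 0 → 40 °C
Reagents that add atoms: tigloyl chloride (13), C/C=C(\C)C(=O)Cl
Why: DMAP-catalysed acylation of the hindered secondary alcohol installs the (E)-2-methylbut-2-enoate of the target; pyridine is used as the weak base so that the acid chloride is not deconjugated through a vinylketene.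

Step 8
Reactants: 14 (1R,2S,6R)-2-(1,3-dithian-2-ylmethyl)-2,5,5-trimethyl-6-[(3-methylbutanoyl)oxy]cyclohept-3-en-1-yl (2E)-2-methylbut-2-enoate
Product: 15 (1R,2S,6R)-2,5,5-trimethyl-6-[(3-methylbutanoyl)oxy]-2-(2-oxoethyl)cyclohept-3-en-1-yl (2E)-2-methylbut-2-enoate
Conditions: PhI(O2CCF3)2 (1.5 equiv), MeCN/H2O 9:1, 0 °C
Reagents that add atoms: water, O
Why: Oxidative hydrolysis of the 1,3-dithiane by the hypervalent iodine reagent (sulfonium formation, then water) releases the aldehyde under conditions that should leave both alkenes and both esters untouched.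

Step 9
Reactants: 15 (1R,2S,6R)-2,5,5-trimethyl-6-[(3-methylbutanoyl)oxy]-2-(2-oxoethyl)cyclohept-3-en-1-yl (2E)-2-methylbut-2-enoate
Product: 16 2-{(1S,5R,7R)-1,4,4-trimethyl-5-[(3-methylbutanoyl)oxy]-7-{[(2E)-2-methylbut-2-enoyl]oxy}cyclohept-2-en-1-yl}acetic acid
Conditions: NaClO2, NaH2PO4, 2-methylbut-2-ene, t-BuOH/H2O, 20 °C
Reagents that add atoms: sodium chlorite, [Na+].[O-]Cl=O
Why: Pinnick oxidation of the aldehyde to the acid, with 2-methylbut-2-ene as hypochlorite scavenger so that the ring alkene and the tiglate are not chlorinated.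

Step 10
Reactants: 16 2-{(1S,5R,7R)-1,4,4-trimethyl-5-[(3-methylbutanoyl)oxy]-7-{[(2E)-2-methylbut-2-enoyl]oxy}cyclohept-2-en-1-yl}acetic acid; 17 2-methoxypropene
Product: 20 (1R,2R,6R)-2-(2-methoxy-2-methyl-4-oxocyclobutyl)-2,5,5-trimethyl-6-[(3-methylbutanoyl)oxy]cyclohept-3-en-1-yl (2E)-2-methylbut-2-enoate (cyclobutane diastereomers), via acid chloride 18 (not isolated), via ketene 19 (not isolated)
Conditions: (COCl)2 (1.5 equiv), DMF (cat.), CH2Cl2, 0 → 20 °C, evaporate; then Et3N (1.5 equiv), 17 (10 equiv), MeCN, 70 °C, sealed tube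
Reagents that add atoms: 2-methoxypropene (17), C=C(C)OC
Why: Dehydrochlorination of the acid chloride gives a hindered, dimerisation-resistant alkylketene that undergoes thermal [2+2] cycloaddition with the enol ether, the ketene carbonyl carbon bonding to the CH2 terminus, to give the 2-substituted 3-methoxy-3-methylcyclobutanone; its diastereomers converge in step 11.

Step 11
Reactants: 20 (1R,2R,6R)-2-(2-methoxy-2-methyl-4-oxocyclobutyl)-2,5,5-trimethyl-6-[(3-methylbutanoyl)oxy]cyclohept-3-en-1-yl (2E)-2-methylbut-2-enoate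
Product: 22 3-methoxy-7-[(3-methylbutanoyl)oxy]-1-oxolongipinan-9-yl (2E)-2-methylbut-2-enoate (ring stereocentres as in 23, both C3 epimers), via zwitterion 21 (not isolated)
Conditions: EtAlCl2 (4 equiv), CH2Cl2, −78 → −20 °C; aq. NaHCO3
Reagents that add atoms: none
Why: Proposed new method: EtAlCl2 binds the cyclobutanone oxygen (the two ester carbonyls take up further equivalents) and the strained, more substituted C11–C3 bond, pushed by the methoxy group, breaks heterolytically to the 1,4-zwitterion 21 (aluminium enolate at O1/C11, methoxycarbenium at C3), whose cation is attacked by C4 of the ring alkene while the positive charge arriving at C5 is taken at once by the enolate carbon C11; the diastereomers of 20 converge because C11 and C3 are planar in 21. The closest known reaction type is the Lewis-acid-promoted formal [4+2] cycloaddition of 3-alkoxycyclobutanones with alkenes (allylsilanes, and tethered trisubstituted alkenes that give fused rings), a two-carbon ring expansion of the four-membered ketone; new here are the one-atom tether (C10), which turns the second bond formation into a cyclobutane closure, and the unactivated 1,2-disubstituted alkene. The C3–C4 bond closes the six-membered ring C1–C2–C3–C4–C10–C11 by cation–olefin attack in the 6-exo mode (C5 stays outside the ring), and the C5–C11 bond closes the cyclobutane C4–C5–C11–C10, and with it the cyclohexanone ring C1–C2–C3–C4–C5–C11, by collapse of a 1,4-ion pair (4-exo closure at a cationic carbon). C4, C5 and C11 are all dictated by the quaternary C10: the chain hangs from the ring face syn to O9, so C3 must bond to that face of C4, the six-membered ring is cis-fused, and the bridged cyclobutane admits only one configuration at C5 and C11; C3 forms as a mixture that step 12 erases. Needed are cleavage of C11–C3 and not C2–C3 (the more substituted and more strained bond, the one that breaks in the known chemistry), attack through C4 and not C5 (six- against seven-membered ring), and C–C collapse faster than a methyl shift from C6, proton loss from C4 or capture by the C7 ester; the last should be secured because the enolate carbon sits 1,4 to C5 on the same face within bonding distance, because O-alkylation of the enolate is impossible (it would give a bridgehead enol ether in a bicyclo[2.2.2] frame), and because the ester carbonyls are engaged by the excess Lewis acid at low temperature.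

Step 12
Reactants: 22 3-methoxy-7-[(3-methylbutanoyl)oxy]-1-oxolongipinan-9-yl (2E)-2-methylbut-2-enoate
Product: 23 (4R,5S,7R,9R,10R,11R)-7-[(3-methylbutanoyl)oxy]-1-oxolongipin-2-en-9-yl (2E)-2-methylbut-2-enoate (target)
Conditions: DBU (1.5 equiv), CH2Cl2, 20 °C
Reagents that add atoms: none
Why: E1cB elimination of methanol from the β-methoxy ketone gives the conjugated C2=C3 enone; C11 is a bridgehead and cannot enolise, so no stereocentre is at risk.

**Compound list**

1 | 2,2-dimethylpent-4-enal | C=CCC(C)(C)C=O | starting material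
2 | 3-methylbut-3-en-2-one | CC(=O)C(C)=C | starting material
3 | (5R)-5-hydroxy-2,6,6-trimethylnona-1,8-dien-3-one | C=C(C)C(=O)C[C@@H](O)C(C)(C)CC=C | intermediate
4 | 3-methylbutanal | CC(C)CC=O | starting material
5 | (3R,5R)-3-hydroxy-2,6,6-trimethylnona-1,8-dien-5-yl 3-methylbutanoate | C=C(C)[C@H](O)C[C@@H](OC(=O)CC(C)C)C(C)(C)CC=C | intermediate
6 | (1R,6R)-6-hydroxy-2,2,5-trimethylcyclohept-4-en-1-yl 3-methylbutanoate | O[C@@H]1C[C@@H](OC(=O)CC(C)C)C(C)(C)CC=C1C | intermediate
7 | ethyl vinyl ether (ethoxyethene) | C=COCC | starting material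
8 | N-iodosuccinimide | O=C1CCC(=O)N1I | starting material
9 | (1R,6R)-6-(1-ethoxy-2-iodoethoxy)-2,2,5-trimethylcyclohept-4-en-1-yl 3-methylbutanoate (both acetal epimers) | CCOC(CI)O[C@@H]1C[C@@H](OC(=O)CC(C)C)C(C)(C)CC=C1C | intermediate
10 | (3aS,7R,8aR)-2-ethoxy-3a,6,6-trimethyl-3,3a,6,7,8,8a-hexahydro-2H-cyclohepta[b]furan-7-yl 3-methylbutanoate (cis-fused, both C2 epimers) | O1[C@@H]2C[C@@H](OC(=O)CC(C)C)C(C)(C)C=C[C@@]2(CC1OCC)C | intermediate
11 | propane-1,3-dithiol | SCCCS | starting material
12 | (1R,5S,6R)-5-(1,3-dithian-2-ylmethyl)-6-hydroxy-2,2,5-trimethylcyclohept-3-en-1-yl 3-methylbutanoate | O[C@@H]1C[C@@H](OC(=O)CC(C)C)C(C)(C)C=C[C@@]1(CC2SCCCS2)C | intermediate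
13 | tigloyl chloride, (2E)-2-methylbut-2-enoyl chloride | C/C=C(\C)C(=O)Cl | starting material
14 | (1R,2S,6R)-2-(1,3-dithian-2-ylmethyl)-2,5,5-trimethyl-6-[(3-methylbutanoyl)oxy]cyclohept-3-en-1-yl (2E)-2-methylbut-2-enoate | C/C=C(\C)C(=O)O[C@@H]1C[C@@H](OC(=O)CC(C)C)C(C)(C)C=C[C@@]1(CC2SCCCS2)C | intermediate
15 | (1R,2S,6R)-2,5,5-trimethyl-6-[(3-methylbutanoyl)oxy]-2-(2-oxoethyl)cyclohept-3-en-1-yl (2E)-2-methylbut-2-enoate | C/C=C(\C)C(=O)O[C@@H]1C[C@@H](OC(=O)CC(C)C)C(C)(C)C=C[C@@]1(CC=O)C | intermediate
16 | 2-{(1S,5R,7R)-1,4,4-trimethyl-5-[(3-methylbutanoyl)oxy]-7-{[(2E)-2-methylbut-2-enoyl]oxy}cyclohept-2-en-1-yl}acetic acid | C/C=C(\C)C(=O)O[C@@H]1C[C@@H](OC(=O)CC(C)C)C(C)(C)C=C[C@@]1(CC(=O)O)C | intermediate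
17 | 2-methoxypropene | C=C(C)OC | starting material
18 | acid chloride of 16 (same ring configuration; not isolated) | C/C=C(\C)C(=O)O[C@@H]1C[C@@H](OC(=O)CC(C)C)C(C)(C)C=C[C@@]1(CC(=O)Cl)C | intermediate
19 | ketene from 18, the ring carbon C10 bearing CH=C=O (same ring configuration; not isolated) | C/C=C(\C)C(=O)O[C@@H]1C[C@@H](OC(=O)CC(C)C)C(C)(C)C=C[C@@]1(C=C=O)C | intermediate
20 | (1R,2R,6R)-2-(2-methoxy-2-methyl-4-oxocyclobutyl)-2,5,5-trimethyl-6-[(3-methylbutanoyl)oxy]cyclohept-3-en-1-yl (2E)-2-methylbut-2-enoate (cyclobutane diastereomers) | C/C=C(\C)C(=O)O[C@@H]1C[C@@H](OC(=O)CC(C)C)C(C)(C)C=C[C@@]1(C2C(=O)CC2(C)OC)C | intermediate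
21 | 1,4-zwitterion: ethyldichloroaluminate enolate at O1/C11 and methoxycarbenium at C3, side chain on C10 of the cycloheptene (not isolated) | C/C=C(\C)C(=O)O[C@@H]1C[C@@H](OC(=O)CC(C)C)C(C)(C)C=C[C@@]1(C=C(O[Al-](Cl)(Cl)CC)CC(C)=[O+]C)C | intermediate
22 | 3-methoxy-7-[(3-methylbutanoyl)oxy]-1-oxolongipinan-9-yl (2E)-2-methylbut-2-enoate (C4, C5, C7, C9, C10, C11 as in 23; both C3 epimers) | C/C=C(\C)C(=O)O[C@@H]1C[C@@H](OC(=O)CC(C)C)C(C)(C)[C@@H]2[C@H]3C(=O)CC(C)(OC)[C@@H]2[C@]31C | intermediate
23 | (4R,5S,7R,9R,10R,11R)-7-[(3-methylbutanoyl)oxy]-1-oxolongipin-2-en-9-yl (2E)-2-methylbut-2-enoate | C/C=C(\C)C(=O)O[C@@H]1C[C@@H](OC(=O)CC(C)C)C(C)(C)[C@@H]2[C@H]3C(=O)C=C(C)[C@@H]2[C@]31C | target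

**Totals**

Total step count: 12. Longest linear sequence: 12 steps (from 1 and 2; all other inputs are commercial reagents used directly).

**Steps most likely to fail**

1. Step 11 (proposed new method). The cationic centre that develops at C5 may be lost before the four-membered ring closes: by a 1,2-methyl shift from C6, by proton loss from C4, or by capture by chloride or the C7 ester carbonyl. The zwitterion may also simply tautomerise to the open-chain β-methoxy enone. The fallback makes the two bonds in separate, known operations; it sets out from 20 and returns at 23. Compound 20 is treated with TiCl4 in CH2Cl2 at −78 °C. The cyclobutanone opens as before, but in the chloride-rich medium the six-membered ring should close as a Prins-type carbocyclisation with halide termination, chloride adding to C5 on the face opposite to the new C3–C4 bond. This gives the cis-fused chloro β-methoxy ketone F1. DBU then removes methanol to give the chloro enone F2. KN(SiMe3)2 (THF, −78 → 0 °C) forms the α′-enolate at C11, which displaces the chloride at C5 from the opposite face. This is the intramolecular enolate alkylation of classical pinane-type cyclobutane closures, and it delivers 23.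

2. Step 5. Radical generation at zerovalent palladium may be slow, the cyclised C4 radical may be reduced, or closure may occur 6-endo at C4 instead of forming the quaternary centre. The fallback replaces the acetal tether and the palladium chemistry by an ester tether and an atom-transfer radical chain; it sets out from 6 and returns at 12. Compound 6 is esterified with iodoacetic acid (DCC, DMAP) to the iodoacetate F3. Et3B/air in water starts an iodine-atom-transfer 5-exo cyclisation to the cis-fused iodo lactone F4. DBU in toluene at 80 °C eliminates hydrogen iodide, which can only go towards C5, giving the unsaturated lactone F5. i-Bu2AlH (1.05 equiv, CH2Cl2, −78 °C) should reduce the strained γ-lactone in preference to the hindered isovalerate, giving the lactol F6. F6 with 11 and BF3·OEt2 gives 12.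

3. Step 10. Dehydrochlorination of the neopentyl-type acid chloride may be sluggish, the ketene may be lost to dimer or moisture, and 20 may lose methanol on isolation. The fallback reaches the same cyclobutanone through a keteniminium salt instead of a free ketene; it sets out from 16 and returns at 20. Compound 16 is converted, via its acid chloride and dimethylamine, into the N,N-dimethylamide F7. Tf2O and 2,4,6-collidine in CH2Cl2 generate the keteniminium triflate, which undergoes [2+2] cycloaddition with 17. Hydrolysis of the cyclobutaniminium salt with aq. NaHCO3 gives 20.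

**Further compounds**

F1 | step 11 | 5-chloro-3-methoxy-5,11-seco-longipinan-1-one 7-(3-methylbutanoate) 9-[(2E)-2-methylbut-2-enoate], cis-fused, chlorine anti to the C3–C4 bond | C/C=C(\C)C(=O)O[C@@H]1C[C@@H](OC(=O)CC(C)C)C(C)(C)[C@@H](Cl)[C@@H]2C(C)(OC)CC(=O)C[C@]12C
F2 | step 11 | 5-chloro-5,11-seco-longipin-2-en-1-one 7-(3-methylbutanoate) 9-[(2E)-2-methylbut-2-enoate] | C/C=C(\C)C(=O)O[C@@H]1C[C@@H](OC(=O)CC(C)C)C(C)(C)[C@@H](Cl)[C@@H]2C(C)=CC(=O)C[C@]12C
F3 | step 5 | (1R,6R)-6-[(iodoacetyl)oxy]-2,2,5-trimethylcyclohept-4-en-1-yl 3-methylbutanoate | O=C(CI)O[C@@H]1C[C@@H](OC(=O)CC(C)C)C(C)(C)CC=C1C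
F4 | step 5 | cis-fused 4-iodo-3a,6,6-trimethyl-2-oxooctahydro-2H-cyclohepta[b]furan-7-yl 3-methylbutanoate (ring-fusion and C7 configuration as in 10, C4 epimers) | O1[C@@H]2C[C@@H](OC(=O)CC(C)C)C(C)(C)CC(I)[C@@]2(CC1=O)C
F5 | step 5 | (3aS,7R,8aR)-3a,6,6-trimethyl-2-oxo-3,3a,6,7,8,8a-hexahydro-2H-cyclohepta[b]furan-7-yl 3-methylbutanoate | O1[C@@H]2C[C@@H](OC(=O)CC(C)C)C(C)(C)C=C[C@@]2(CC1=O)C
F6 | step 5 | (3aS,7R,8aR)-2-hydroxy-3a,6,6-trimethyl-3,3a,6,7,8,8a-hexahydro-2H-cyclohepta[b]furan-7-yl 3-methylbutanoate (both anomers) | O1[C@@H]2C[C@@H](OC(=O)CC(C)C)C(C)(C)C=C[C@@]2(CC1O)C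
F7 | step 10 | 2-{(1S,5R,7R)-1,4,4-trimethyl-5-[(3-methylbutanoyl)oxy]-7-{[(2E)-2-methylbut-2-enoyl]oxy}cyclohept-2-en-1-yl}-N,N-dimethylacetamide | C/C=C(\C)C(=O)O[C@@H]1C[C@@H](OC(=O)CC(C)C)C(C)(C)C=C[C@@]1(CC(=O)N(C)C)C
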